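Numbering: in each half C1 is the ester carbonyl, C4 the oxazole carbon that carries the chain, C14 the ester carbinol and C19 the end methyl. The epoxide half (oxazole A) is unprimed and the methoxy half (oxazole B) primed, and the 30-membered ring is held by the esters C1–O14′ and C1′–O14.
Enabling feature: outside that ring, C16 and C16′ are the same (S)-configured (E)-propenyl carbinol, each on a hydrogen-free quaternary carbon (C15, C15′). The first cuts are therefore C16–C17 and C16′–C17′, leading to a non-enolisable macrocyclic dialdehyde and two molecules of (E)-1-bromopropene.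
Further cuts: ester C1′–O14 (ring opening), C5=C6 (olefination between the halves), C10′–C11′ and C8′–C9′ (two alkyne couplings on (Z)-1,2-dichloroethene), ester C1–O14′, C7=C8, C10–C11, and C13–C14 / C13′–C14′.
Forward: one aldehyde from neopentyl glycol is propargylated to both enantiomers. The S alkyne grows into the C6–C16 epoxy enal. The R alkyne is acylated by the oxazole A phosphonate and coupled with the serine-derived oxazole B chloroenyne, and the enediyne is reduced to the triene. The halves then join at C5=C6, the macrocycle closes by lactonisation at O14, and C16/C16′ are raised to aldehydes.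
Stereochemistry: C14 (S) and C14′ (R) come from (S)- and (R)-BINOL/Ti(OiPr)4 propargylation, C6′ (R) from (R)-BINOL/Ti(OiPr)4 allylation, and C9 (S)/C10 (R) from Sharpless epoxidation of a Z olefin with L-(+)-DET. Z alkenes come from Z halides and syn semireductions, E alkenes from stabilised olefinations, and C16/C16′ (S,S) from the chiral ligand on chromium.

Key step: step 27

Assumption: the (S)-valinol-derived oxazoline–sulfonamide is taken as the ligand antipode that sends an alkenylchromium reagent to the Si face of an α-quaternary aldehyde. If a trial on a simple 3-acyloxy-2,2-dimethylpropanal shows the opposite sense, its enantiomer is used and nothing else changes.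
Remark: from the first cis-divinyl oxirane onward, all operations run at or below room temperature, in the dark and on base-washed silica, because this motif can ring-expand by a Cope-type shift on heating and opens with acid.

Step 1
Reactants: 1 2,2-dimethylpropane-1,3-diol
Product: 2 3-[(tert-butyldimethylsilyl)oxy]-2,2-dimethylpropan-1-ol
Conditions: NaH (1 equiv), THF, 0 °C → rt; TBSCl, rt
Reagents that add atoms: tert-butyldimethylsilyl chloride, CC(C)(C)[Si](C)(C)Cl
Why: O-Silylation of the monosodium alkoxide, which precipitates from THF and so reacts only once, desymmetrises the diol and fixes the later C16 as a silyl ether.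

Step 2
Reactants: 2 3-[(tert-butyldimethylsilyl)oxy]-2,2-dimethylpropan-1-ol
Product: 3 3-[(tert-butyldimethylsilyl)oxy]-2,2-dimethylpropanal
Conditions: (COCl)2, DMSO, CH2Cl2, −78 °C; Et3N, −78 °C → rt
Reagents that add atoms: none
Why: Swern oxidation stops at the aldehyde, and the quaternary α-carbon (the later C15) rules out enolisation.

Step 3
Reactants: 3 3-[(tert-butyldimethylsilyl)oxy]-2,2-dimethylpropanal; 4 tributyl(propa-1,2-dien-1-yl)stannane
Product: 5 (3S)-1-[(tert-butyldimethylsilyl)oxy]-2,2-dimethylhex-5-yn-3-ol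
Conditions: (S)-BINOL, Ti(OiPr)4 (cat.), 4 Å MS, CH2Cl2, −20 °C; aq. NaHCO3
Reagents that add atoms: none
Why: In this Keck-type catalytic asymmetric propargylation the allenylstannane attacks through its γ-carbon (SE2′) the Si face of the aldehyde bound to the (S)-BINOL–titanium Lewis acid, which forms C13–C14 and sets C14 as S.

Step 4
Reactants: 6 ethyl (2Z)-3-iodoprop-2-enoate
Product: 7 (2Z)-3-iodoprop-2-en-1-ol
Conditions: i-Bu2AlH, CH2Cl2, −78 °C; aq. potassium sodium tartrate
Reagents that add atoms: none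
Why: Ester reduction with i-Bu2AlH at low temperature gives the allylic alcohol without touching the C–I bond or its Z geometry.

Step 5
Reactants: 5 (3S)-1-[(tert-butyldimethylsilyl)oxy]-2,2-dimethylhex-5-yn-3-ol; 7 (2Z)-3-iodoprop-2-en-1-ol
Product: 8 (2Z,7S)-9-[(tert-butyldimethylsilyl)oxy]-8,8-dimethylnon-2-en-4-yne-1,7-diol
Conditions: PdCl2(PPh3)2, CuI (cat.), i-Pr2NH, THF, rt
Reagents that add atoms: none
Why: Sonogashira coupling forms C10–C11 with retention of the Z alkenyl iodide geometry and needs no protection of the two hydroxyl groups.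

Step 6
Reactants: 8 (2Z,7S)-9-[(tert-butyldimethylsilyl)oxy]-8,8-dimethylnon-2-en-4-yne-1,7-diol
Product: 9 (3S)-1-[(tert-butyldimethylsilyl)oxy]-6-[(2R,3S)-3-(hydroxymethyl)oxiran-2-yl]-2,2-dimethylhex-5-yn-3-ol
Conditions: Ti(OiPr)4, L-(+)-DET (cat.), t-BuOOH, 4 Å MS, CH2Cl2, −20 °C
Reagents that add atoms: tert-butyl hydroperoxide, CC(C)(C)OO
Why: Sharpless asymmetric epoxidation is steered by the allylic C8 hydroxyl to C9=C10 only, L-(+)-DET selects the face that gives 9S,10R, the syn oxygen transfer turns the Z olefin into the cis oxirane, and the wrong-face product is a separable diastereomer because C14 is already set.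

Step 7
Reactants: 9 (3S)-1-[(tert-butyldimethylsilyl)oxy]-6-[(2R,3S)-3-(hydroxymethyl)oxiran-2-yl]-2,2-dimethylhex-5-yn-3-ol
Product: 10 (3S,5Z)-1-[(tert-butyldimethylsilyl)oxy]-6-[(2R,3S)-3-(hydroxymethyl)oxiran-2-yl]-2,2-dimethylhex-5-en-3-ol
Conditions: H2 (1 atm), Pd/CaCO3 poisoned with Pb(OAc)2, quinoline, EtOAc, 0 °C → rt
Reagents that add atoms: none
Why: Lindlar semihydrogenation adds hydrogen syn to C11≡C12 and stops at the Z alkene, with quinoline holding back over-reduction and cleavage of the propargylic C10–O bond.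

Step 8
Reactants: 10 (3S,5Z)-1-[(tert-butyldimethylsilyl)oxy]-6-[(2R,3S)-3-(hydroxymethyl)oxiran-2-yl]-2,2-dimethylhex-5-en-3-ol; 11 (triphenyl-λ5-phosphanylidene)acetaldehyde
Product: 13 (2E)-3-{(2S,3R)-3-[(1Z,4S)-6-[(tert-butyldimethylsilyl)oxy]-4-hydroxy-5,5-dimethylhex-1-en-1-yl]oxiran-2-yl}prop-2-enal, via cis-epoxy aldehyde 12 (not isolated)
Conditions: [Cu(MeCN)4]OTf, 2,2′-bipyridine, TEMPO, N-methylimidazole (cat.), air, MeCN, rt; then 11, CH2Cl2, rt
Reagents that add atoms: none
Why: Copper/TEMPO aerobic oxidation (Stahl type) takes only the primary C8 alcohol under non-acidic conditions and leaves the hindered C14 carbinol, and the stabilised ylide traps the epimerisable cis-epoxy aldehyde at once in an E-selective Wittig reaction that forms C7=C8.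

Step 9
Reactants: 3 3-[(tert-butyldimethylsilyl)oxy]-2,2-dimethylpropanal; 4 tributyl(propa-1,2-dien-1-yl)stannane
Product: 14 (3R)-1-[(tert-butyldimethylsilyl)oxy]-2,2-dimethylhex-5-yn-3-ol
Conditions: (R)-BINOL, Ti(OiPr)4 (cat.), 4 Å MS, CH2Cl2, −20 °C; aq. NaHCO3
Reagents that add atoms: none
Why: The same Keck-type asymmetric propargylation with the mirror-image (R)-BINOL–titanium catalyst attacks the Re face, forms C13′–C14′ and sets C14′ as R.

Step 10
Reactants: 15 methyl 2-(chloromethyl)-1,3-oxazole-4-carboxylate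
Product: 16 methyl 2-[(diethoxyphosphoryl)methyl]-1,3-oxazole-4-carboxylate
Conditions: P(OEt)3, NaI (cat.), neat, 130 °C
Reagents that add atoms: triethyl phosphite, CCOP(OCC)OCC
Why: Michaelis–Arbuzov reaction of the activated heterobenzylic chloride, speeded by halide exchange in the flask, installs the C5 phosphonate on oxazole A.

Step 11
Reactants: 16 methyl 2-[(diethoxyphosphoryl)methyl]-1,3-oxazole-4-carboxylate
Product: 17 2-[(diethoxyphosphoryl)methyl]-1,3-oxazole-4-carboxylic acid
Conditions: LiOH, THF/H2O, 0 °C → rt; 1 M HCl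
Reagents that add atoms: lithium hydroxide, [Li+].[OH-]
Why: Saponification of the unhindered methyl ester leaves the diethyl phosphonate untouched.

Step 12
Reactants: 14 (3R)-1-[(tert-butyldimethylsilyl)oxy]-2,2-dimethylhex-5-yn-3-ol; 17 2-[(diethoxyphosphoryl)methyl]-1,3-oxazole-4-carboxylic acid
Product: 18 (3R)-1-[(tert-butyldimethylsilyl)oxy]-2,2-dimethylhex-5-yn-3-yl 2-[(diethoxyphosphoryl)methyl]-1,3-oxazole-4-carboxylate
Conditions: DCC, DMAP, CH2Cl2, 0 °C → rt
Reagents that add atoms: none
Why: Steglich esterification acylates the neopentylic carbinol at oxygen, so C14′ keeps its configuration and the final C1–O14′ ester doubles as the protecting group of that hydroxyl.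

Step 13
Reactants: 19 3-(trimethylsilyl)prop-2-ynal; 20 tributyl(prop-2-en-1-yl)stannane
Product: 21 (3R)-1-(trimethylsilyl)hex-5-en-1-yn-3-ol
Conditions: (R)-BINOL, Ti(OiPr)4 (cat.), 4 Å MS, CH2Cl2, −20 °C; aq. NaHCO3
Reagents that add atoms: none
Why: Keck asymmetric allylation with the (R)-BINOL–titanium catalyst delivers the allyl group to the Re face of the ynal and sets C6′ as R.

Step 14
Reactants: 21 (3R)-1-(trimethylsilyl)hex-5-en-1-yn-3-ol
Product: 22 [(3R)-3-methoxyhex-5-en-1-yn-1-yl]trimethylsilane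
Conditions: Me3OBF4, 1,8-bis(dimethylamino)naphthalene, CH2Cl2, 0 °C → rt
Reagents that add atoms: trimethyloxonium tetrafluoroborate, C[O+](C)C.F[B-](F)(F)F
Why: O-Methylation with Meerwein salt and a non-nucleophilic proton scavenger avoids the alkoxide that would endanger the C-silyl group.

Step 15
Reactants: 22 [(3R)-3-methoxyhex-5-en-1-yn-1-yl]trimethylsilane
Product: 24 (3R)-3-methoxy-5-(trimethylsilyl)pent-4-ynoic acid, via β-methoxy aldehyde 23 (not isolated)
Conditions: O3, CH2Cl2, −78 °C; Me2S; then NaClO2, NaH2PO4, 2-methylbut-2-ene, t-BuOH/H2O, 0 °C → rt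
Reagents that add atoms: ozone, [O-][O+]=O; sodium chlorite, [Na+].[O-]Cl=O
Why: Ozonolysis cleaves the terminal alkene much faster than the silylated alkyne, and Pinnick oxidation of the crude aldehyde outruns β-elimination of methanol and leaves C6′ untouched.

Step 16
Reactants: 24 (3R)-3-methoxy-5-(trimethylsilyl)pent-4-ynoic acid; 25 L-serine methyl ester hydrochloride
Product: 26 methyl N-[(3R)-3-methoxy-5-(trimethylsilyl)pent-4-ynoyl]-L-serinate
Conditions: EDC·HCl, HOBt, i-Pr2NEt, CH2Cl2, 0 °C → rt
Reagents that add atoms: none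
Why: Carbodiimide/HOBt amide coupling joins the acid to the free-based serine ester without affecting either stereocentre.

Step 17
Reactants: 26 methyl N-[(3R)-3-methoxy-5-(trimethylsilyl)pent-4-ynoyl]-L-serinate
Product: 28 methyl 2-[(2R)-2-methoxy-4-(trimethylsilyl)but-3-yn-1-yl]-1,3-oxazole-4-carboxylate, via oxazoline 27 (not isolated)
Conditions: Deoxo-Fluor, CH2Cl2, −20 °C; then BrCCl3, DBU, 0 °C → rt
Reagents that add atoms: none
Why: Cyclodehydration of the β-hydroxy amide with Deoxo-Fluor followed by BrCCl3/DBU dehydrogenation of the oxazoline is the standard one-pot route to 2,4-disubstituted oxazoles and forms oxazole B, the serine stereocentre being erased on purpose.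

Step 18
Reactants: 28 methyl 2-[(2R)-2-methoxy-4-(trimethylsilyl)but-3-yn-1-yl]-1,3-oxazole-4-carboxylate
Product: 29 methyl 2-[(2R)-2-methoxybut-3-yn-1-yl]-1,3-oxazole-4-carboxylate
Conditions: K2CO3 (cat.), MeOH, 0 °C
Reagents that add atoms: none
Why: Base-catalysed methanolytic protodesilylation frees the terminal alkyne at C8′ under conditions too mild for loss of methanol across C5′–C6′.

Step 19
Reactants: 29 methyl 2-[(2R)-2-methoxybut-3-yn-1-yl]-1,3-oxazole-4-carboxylate; 30 (Z)-1,2-dichloroethene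
Product: 31 methyl 2-[(2R,5Z)-6-chloro-2-methoxyhex-5-en-3-yn-1-yl]-1,3-oxazole-4-carboxylate
Conditions: 30 (excess), Pd(PPh3)4, CuI (cat.), piperidine, THF, rt
Reagents that add atoms: none
Why: Sonogashira coupling with a large excess of the dichloride stops after one C–Cl bond has reacted, forms C8′–C9′ and keeps the Z geometry.

Step 20
Reactants: 18 (3R)-1-[(tert-butyldimethylsilyl)oxy]-2,2-dimethylhex-5-yn-3-yl 2-[(diethoxyphosphoryl)methyl]-1,3-oxazole-4-carboxylate; 31 methyl 2-[(2R,5Z)-6-chloro-2-methoxyhex-5-en-3-yn-1-yl]-1,3-oxazole-4-carboxylate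
Product: 32 methyl 2-[(2R,5Z,10R)-12-[(tert-butyldimethylsilyl)oxy]-10-({2-[(diethoxyphosphoryl)methyl]-1,3-oxazole-4-carbonyl}oxy)-2-methoxy-11,11-dimethyldodec-5-ene-3,7-diyn-1-yl]-1,3-oxazole-4-carboxylate
Conditions: PdCl2(PhCN)2, CuI (cat.), piperidine, THF, rt
Reagents that add atoms: none
Why: A second Sonogashira coupling, for which the enyne-activated alkenyl chloride is a proven partner, forms C10′–C11′ with retention and gives the (Z)-enediyne.

Step 21
Reactants: 32 the (Z)-enediyne phosphonate diester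
Product: 33 methyl 2-[(2R,3Z,5Z,7Z,10R)-12-[(tert-butyldimethylsilyl)oxy]-10-({2-[(diethoxyphosphoryl)methyl]-1,3-oxazole-4-carbonyl}oxy)-2-methoxy-11,11-dimethyldodeca-3,5,7-trien-1-yl]-1,3-oxazole-4-carboxylate
Conditions: Zn(Cu/Ag), MeOH/H2O/THF, rt, dark
Reagents that add atoms: none
Why: Boland reduction with Zn(Cu/Ag) adds hydrogen syn to alkynes that are conjugated with an alkene, so both triple bonds become Z alkenes without over-reduction and without harm to esters, phosphonate or silyl ether.

Step 22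
Reactants: 33 the (7′Z,9′Z,11′Z)-triene phosphonate diester; 13 the C6–C16 hydroxy epoxy enal
Product: 34 seco methyl ester (C1′ CO2Me and free C14 hydroxyl at the chain ends; C1–O14′ ester; 5E,7E diene; 9S,10R cis oxirane; 11Z alkene; C16 and C16′ as TBS ethers)
Conditions: LiCl, DBU, MeCN, 0 °C; then 13, 0 °C → rt
Reagents that add atoms: none
Why: Horner–Wadsworth–Emmons olefination under Masamune–Roush conditions, in which lithium bridges the phosphoryl oxygen and the nitrogen of oxazole A so that DBU suffices as base, forms C5=C6 with E geometry and tolerates the free C14 hydroxyl and the oxirane.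

Step 23
Reactants: 34 seco methyl ester
Product: 35 seco acid (free C1′ carboxylic acid and free C14 hydroxyl)
Conditions: LiOH, THF/H2O, 0 °C; aq. NaH2PO4, 0 °C
Reagents that add atoms: lithium hydroxide, [Li+].[OH-]
Why: Saponification is selective because the methyl ester at C1′ is unhindered whereas the C1–O14′ ester is shielded by the quaternary C15′, and the oxirane is inert to hydroxide at this temperature.

Step 24
Reactants: 35 seco acid
Product: 36 30-membered bis-lactone with C16 and C16′ as TBS ethers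
Conditions: 2-methyl-6-nitrobenzoic anhydride (MNBA), DMAP, CH2Cl2 (1 mM, slow addition), rt
Reagents that add atoms: none
Why: Shiina macrolactonisation activates C1′ as a mixed anhydride at room temperature under basic conditions, and high dilution favours closure of the 30-membered ring at O14 with retention at C14.

Step 25
Reactants: 36 macrocyclic bis(TBS ether)
Product: 37 macrocyclic C16,C16′ diol
Conditions: HF·pyridine, pyridine, THF, 0 °C → rt
Reagents that add atoms: none
Why: Fluoride-mediated desilylation with pyridine-buffered HF·pyridine is close to neutral, which protects the bis-allylic oxirane from acid and avoids the free alkoxide that would trigger acyl shift from O14 or O14′ to the new primary hydroxyl.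

Step 26
Reactants: 37 macrocyclic C16,C16′ diol
Product: 38 macrocyclic C16,C16′ dialdehyde
Conditions: Dess–Martin periodinane, pyridine, CH2Cl2, 0 °C
Reagents that add atoms: none
Why: Dess–Martin oxidation buffered with pyridine converts both neopentyl alcohols into aldehydes without touching polyenes or oxirane, and the products cannot enolise.

Step 27
Reactants: 38 macrocyclic C16,C16′ dialdehyde; 39 (E)-1-bromoprop-1-ene (two molecules enter the product)
Product: 40 CNP0284709.4 (target)
Conditions: CrCl2, (S)-N-[2-(4-isopropyl-4,5-dihydro-1,3-oxazol-2-yl)-6-methoxyphenyl]methanesulfonamide, Et3N, THF, rt; NiCl2 (cat.), 39 (excess), rt; then 38, rt; aq. NaHCO3/L-serine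
Reagents that add atoms: none
Why: NiCl2 is reduced in the flask to zerovalent nickel, which inserts into the C–Br bond of 39 and hands the propenyl group with retained E geometry to chromium; the resulting ligand-bound propenyl species of trivalent chromium adds to the C16 and the C16′ carbonyl, and water releases both carbinols from their chromium alkoxides. The closest known reaction type is the ligand-controlled asymmetric Nozaki–Hiyama–Kishi alkenylation of aldehydes, run here twice in one flask, and no ring is closed. Both new centres need Si-face attack, and the controlling element at each is the oxazoline–sulfonamide on chromium, used in a full equivalent to the metal so that no unligated reagent adds; the resident O14 acyloxy group should reinforce this sense at C16 (1,3-anti product), while O14′ should oppose it at C16′ (1,3-syn product), where the ligand has to dominate. The step needs aldehyde-only reactivity, which rests on the known indifference of alkenylchromium reagents to esters, oxazoles and polyenes and on C15 and C15′ carrying no hydrogen, so that neither enolisation nor loss of the β-acyloxy group can occur. The vinyl oxirane is the one group that divalent chromium might reduce, so 38 is added last to a mixture in which excess 39 has already consumed most of the reductant, and no iodide or extra Lewis acid is present. The chromium alkoxides are weak nucleophiles, so acyl shift from O14 or O14′ is not expected before the mild work-up.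

Compound list
1 | 2,2-dimethylpropane-1,3-diol | OCC(C)(C)CO | starting material
2 | 3-[(tert-butyldimethylsilyl)oxy]-2,2-dimethylpropan-1-ol | CC(C)(C)[Si](C)(C)OCC(C)(C)CO | intermediate
3 | 3-[(tert-butyldimethylsilyl)oxy]-2,2-dimethylpropanal | CC(C)(C)[Si](C)(C)OCC(C)(C)C=O | intermediate
4 | tributyl(propa-1,2-dien-1-yl)stannane | C=C=C[Sn](CCCC)(CCCC)CCCC | starting material
5 | (3S)-1-[(tert-butyldimethylsilyl)oxy]-2,2-dimethylhex-5-yn-3-ol | C#CC[C@H](O)C(C)(C)CO[Si](C)(C)C(C)(C)C | intermediate
6 | ethyl (2Z)-3-iodoprop-2-enoate | CCOC(=O)/C=C\I | starting material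
7 | (2Z)-3-iodoprop-2-en-1-ol | OC/C=C\I | intermediate
8 | (2Z,7S)-9-[(tert-butyldimethylsilyl)oxy]-8,8-dimethylnon-2-en-4-yne-1,7-diol | OC/C=C\C#CC[C@H](O)C(C)(C)CO[Si](C)(C)C(C)(C)C | intermediate
9 | (3S)-1-[(tert-butyldimethylsilyl)oxy]-6-[(2R,3S)-3-(hydroxymethyl)oxiran-2-yl]-2,2-dimethylhex-5-yn-3-ol | CC(C)(C)[Si](C)(C)OCC(C)(C)[C@@H](O)CC#C[C@H]1O[C@H]1CO | intermediate
10 | (3S,5Z)-1-[(tert-butyldimethylsilyl)oxy]-6-[(2R,3S)-3-(hydroxymethyl)oxiran-2-yl]-2,2-dimethylhex-5-en-3-ol | CC(C)(C)[Si](C)(C)OCC(C)(C)[C@@H](O)C/C=C\[C@H]1O[C@H]1CO | intermediate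
11 | (triphenyl-λ5-phosphanylidene)acetaldehyde | O=CC=P(c1ccccc1)(c1ccccc1)c1ccccc1 | starting material
12 | (2R,3R)-3-[(1Z,4S)-6-[(tert-butyldimethylsilyl)oxy]-4-hydroxy-5,5-dimethylhex-1-en-1-yl]oxirane-2-carbaldehyde (cis; not isolated) | CC(C)(C)[Si](C)(C)OCC(C)(C)[C@@H](O)C/C=C\[C@H]1O[C@H]1C=O | intermediate
13 | (2E)-3-{(2S,3R)-3-[(1Z,4S)-6-[(tert-butyldimethylsilyl)oxy]-4-hydroxy-5,5-dimethylhex-1-en-1-yl]oxiran-2-yl}prop-2-enal | CC(C)(C)[Si](C)(C)OCC(C)(C)[C@@H](O)C/C=C\[C@H]1O[C@H]1/C=C/C=O | intermediate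
14 | (3R)-1-[(tert-butyldimethylsilyl)oxy]-2,2-dimethylhex-5-yn-3-ol | C#CC[C@@H](O)C(C)(C)CO[Si](C)(C)C(C)(C)C | intermediate
15 | methyl 2-(chloromethyl)-1,3-oxazole-4-carboxylate | COC(=O)c1coc(CCl)n1 | starting material
16 | methyl 2-[(diethoxyphosphoryl)methyl]-1,3-oxazole-4-carboxylate | COC(=O)c1coc(CP(=O)(OCC)OCC)n1 | intermediate
17 | 2-[(diethoxyphosphoryl)methyl]-1,3-oxazole-4-carboxylic acid | OC(=O)c1coc(CP(=O)(OCC)OCC)n1 | intermediate
18 | (3R)-1-[(tert-butyldimethylsilyl)oxy]-2,2-dimethylhex-5-yn-3-yl 2-[(diethoxyphosphoryl)methyl]-1,3-oxazole-4-carboxylate | CCOP(=O)(OCC)Cc1nc(co1)C(=O)O[C@@H](C(C)(C)CO[Si](C)(C)C(C)(C)C)CC#C | intermediate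
19 | 3-(trimethylsilyl)prop-2-ynal | O=CC#C[Si](C)(C)C | starting material
20 | tributyl(prop-2-en-1-yl)stannane | C=CC[Sn](CCCC)(CCCC)CCCC | starting material
21 | (3R)-1-(trimethylsilyl)hex-5-en-1-yn-3-ol | C=CC[C@@H](O)C#C[Si](C)(C)C | intermediate
22 | [(3R)-3-methoxyhex-5-en-1-yn-1-yl]trimethylsilane | C=CC[C@@H](OC)C#C[Si](C)(C)C | intermediate
23 | (3R)-3-methoxy-5-(trimethylsilyl)pent-4-ynal (not isolated) | O=CC[C@@H](OC)C#C[Si](C)(C)C | intermediate
24 | (3R)-3-methoxy-5-(trimethylsilyl)pent-4-ynoic acid | OC(=O)C[C@@H](OC)C#C[Si](C)(C)C | intermediate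
25 | L-serine methyl ester hydrochloride | COC(=O)[C@@H](N)CO.Cl | starting material
26 | methyl N-[(3R)-3-methoxy-5-(trimethylsilyl)pent-4-ynoyl]-L-serinate | COC(=O)[C@H](CO)NC(=O)C[C@@H](OC)C#C[Si](C)(C)C | intermediate
27 | methyl (4S)-2-[(2R)-2-methoxy-4-(trimethylsilyl)but-3-yn-1-yl]-4,5-dihydro-1,3-oxazole-4-carboxylate (not isolated) | COC(=O)[C@@H]1COC(C[C@@H](OC)C#C[Si](C)(C)C)=N1 | intermediate
28 | methyl 2-[(2R)-2-methoxy-4-(trimethylsilyl)but-3-yn-1-yl]-1,3-oxazole-4-carboxylate | COC(=O)c1coc(C[C@@H](OC)C#C[Si](C)(C)C)n1 | intermediate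
29 | methyl 2-[(2R)-2-methoxybut-3-yn-1-yl]-1,3-oxazole-4-carboxylate | COC(=O)c1coc(C[C@@H](OC)C#C)n1 | intermediate
30 | (Z)-1,2-dichloroethene | Cl/C=C\Cl | starting material
31 | methyl 2-[(2R,5Z)-6-chloro-2-methoxyhex-5-en-3-yn-1-yl]-1,3-oxazole-4-carboxylate | COC(=O)c1coc(C[C@@H](OC)C#C/C=C\Cl)n1 | intermediate
32 | (Z)-enediyne phosphonate diester (C7′≡C8′, 9′Z, C11′≡C12′; C1–O14′ ester; C1′ methyl ester; C16′ OTBS) | CCOP(=O)(OCC)Cc1nc(co1)C(=O)O[C@@H](C(C)(C)CO[Si](C)(C)C(C)(C)C)CC#C/C=C\C#C[C@H](OC)Cc1nc(co1)C(=O)OC | intermediate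
33 | (7′Z,9′Z,11′Z)-triene phosphonate diester | CCOP(=O)(OCC)Cc1nc(co1)C(=O)O[C@@H](C(C)(C)CO[Si](C)(C)C(C)(C)C)C\C=C/C=C\C=C/[C@H](OC)Cc1nc(co1)C(=O)OC | intermediate
34 | seco methyl ester (free C14 hydroxyl, C1′ methyl ester) | CC(C)(C)[Si](C)(C)OCC(C)(C)[C@@H](O)C/C=C\[C@H]1O[C@H]1/C=C/C=C/c1nc(co1)C(=O)O[C@@H](C(C)(C)CO[Si](C)(C)C(C)(C)C)C\C=C/C=C\C=C/[C@H](OC)Cc1nc(co1)C(=O)OC | intermediate
35 | seco acid (free C14 hydroxyl, free C1′ acid) | CC(C)(C)[Si](C)(C)OCC(C)(C)[C@@H](O)C/C=C\[C@H]1O[C@H]1/C=C/C=C/c1nc(co1)C(=O)O[C@@H](C(C)(C)CO[Si](C)(C)C(C)(C)C)C\C=C/C=C\C=C/[C@H](OC)Cc1nc(co1)C(=O)O | intermediate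
36 | 30-membered bis-lactone, C16 and C16′ as TBS ethers | CC(C)(C)[Si](C)(C)OCC(C)(C)[C@@H]1C/C=C\[C@H]2O[C@H]2/C=C/C=C/c2nc(co2)C(=O)O[C@@H](C(C)(C)CO[Si](C)(C)C(C)(C)C)C\C=C/C=C\C=C/[C@H](OC)Cc2nc(co2)C(=O)O1 | intermediate
37 | macrocyclic C16,C16′ diol | OCC(C)(C)[C@@H]1C/C=C\[C@H]2O[C@H]2/C=C/C=C/c2nc(co2)C(=O)O[C@@H](C(C)(C)CO)C\C=C/C=C\C=C/[C@H](OC)Cc2nc(co2)C(=O)O1 | intermediate
38 | macrocyclic C16,C16′ dialdehyde | O=CC(C)(C)[C@@H]1C/C=C\[C@H]2O[C@H]2/C=C/C=C/c2nc(co2)C(=O)O[C@@H](C(C)(C)C=O)C\C=C/C=C\C=C/[C@H](OC)Cc2nc(co2)C(=O)O1 | intermediate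
39 | (E)-1-bromoprop-1-ene | C/C=C/Br | starting material
40 | CNP0284709.4 (6′R,9S,10R,14S,14′R,16S,16′S; 5E,7E,11Z,7′Z,9′Z,11′Z,17E,17′E) | C/C=C/[C@H](O)C(C)(C)[C@@H]1C/C=C\[C@H]2O[C@H]2/C=C/C=C/c2nc(co2)C(=O)O[C@@H](C(C)(C)[C@@H](O)/C=C/C)C\C=C/C=C\C=C/[C@H](OC)Cc2nc(co2)C(=O)O1 | target

Total step count: 27. Longest linear sequence: 15 steps (steps 13 to 27, starting from 19).

Steps most likely to fail

Step 27. Two things may go wrong. Facial control may erode at the mismatched C16′ carbonyl, and divalent chromium may open the C9–C10 vinyl oxirane by electron transfer. The fallback keeps the C16–C17 and C16′–C17′ bond formation on 38 but separates it from the stereocontrol and uses no low-valent metal.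
- Propyne is hydrozirconated with Cp2ZrHCl and transmetalated with Me2Zn (CH2Cl2, 0 °C). The (E)-propenylzinc reagent adds to both aldehydes of 38 to give the C16/C16′-epimeric bis(propenyl carbinol) mixture F1.
- Dess–Martin oxidation with pyridine buffer converges all epimers to the macrocyclic bis[(E)-propenyl ketone] F2.
- Corey–Bakshi–Shibata reduction with (R)-Me-CBS and catecholborane at −78 °C, in which the quaternary C15 or C15′ acts as the large substituent, should give both S carbinols and return to 40.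

Step 24. Slow acylation of the neopentylic O14 may let oligomerisation compete. The free O14 may also attack the allylic oxirane carbon C10 while the seco acid is handled. The fallback swaps the order of ester formation and olefination, so that O14 is capped early and no epoxide-bearing acid exists.
- It sets out from 33, whose methyl ester is saponified (LiOH, THF/H2O, 0 °C) to the triene phosphonate carboxylic acid F3.
- Shiina esterification (MNBA, DMAP, Et3N, CH2Cl2, rt) with 13 gives the open-chain C1′–O14 ester carrying the C5 phosphonate and the C6 enal F4.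
- An intramolecular Horner–Wadsworth–Emmons reaction (LiCl, DBU, MeCN/THF, high dilution) closes the ring at C5=C6 and returns to 36.

Step 7. Hydrogenolysis of the propargylic C10–O bond and over-reduction on palladium may erode the Z vinyl oxirane. The fallback reduces before the oxirane exists.
- It sets out from 8, whose conjugated enyne is reduced with Zn(Cu/Ag) (MeOH/H2O, rt) to (2Z,4Z,7S)-9-[(tert-butyldimethylsilyl)oxy]-8,8-dimethylnona-2,4-diene-1,7-diol F5.
- Sharpless epoxidation with L-(+)-DET, directed by the C8 hydroxyl to C9=C10 only, returns to 10.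

Further compounds
F1 | step 27 | C16/C16′-epimeric bis(propenyl carbinol) mixture | C/C=C/C(O)C(C)(C)[C@@H]1C/C=C\[C@H]2O[C@H]2/C=C/C=C/c2nc(co2)C(=O)O[C@@H](C(C)(C)C(O)/C=C/C)C\C=C/C=C\C=C/[C@H](OC)Cc2nc(co2)C(=O)O1
F2 | step 27 | macrocyclic bis[(E)-propenyl ketone] | C/C=C/C(=O)C(C)(C)[C@@H]1C/C=C\[C@H]2O[C@H]2/C=C/C=C/c2nc(co2)C(=O)O[C@@H](C(C)(C)C(=O)/C=C/C)C\C=C/C=C\C=C/[C@H](OC)Cc2nc(co2)C(=O)O1
F3 | step 24 | triene phosphonate carboxylic acid | CCOP(=O)(OCC)Cc1nc(co1)C(=O)O[C@@H](C(C)(C)CO[Si](C)(C)C(C)(C)C)C\C=C/C=C\C=C/[C@H](OC)Cc1nc(co1)C(=O)O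
F4 | step 24 | open-chain C1′–O14 ester carrying the C5 phosphonate and the C6 enal | CC(C)(C)[Si](C)(C)OCC(C)(C)[C@@H](OC(=O)c1coc(C[C@@H](OC)\C=C/C=C\C=C/C[C@@H](OC(=O)c2coc(CP(=O)(OCC)OCC)n2)C(C)(C)CO[Si](C)(C)C(C)(C)C)n1)C/C=C\[C@H]1O[C@H]1/C=C/C=O
F5 | step 7 | (2Z,4Z,7S)-9-[(tert-butyldimethylsilyl)oxy]-8,8-dimethylnona-2,4-diene-1,7-diol | OC/C=C\C=C/C[C@H](O)C(C)(C)CO[Si](C)(C)C(C)(C)C
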